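In a one-step world a yield is read from one clock, but this flask has a fork. Starting material opens to an intermediate, and two nucleophiles compete for it.

| flask | starting material | first nucleophile | second nucleophile | time | remark |
|---|---|---|---|---|---|
| larch | 31 mM | 93.0 mM | 24.8 mM | 5.0 h | a closed flask charged with all of it at once and left for 5.0 h |
| oak | 31 mM | 93.0 mM | 24.8 mM (fed, over 5.00 h) | 5.0 h | all but second nucleophile at the start; second nucleophile goes in evenly over 5.00 h, the run ends at 5.0 h |
| elm | 31 mM | 93.0 mM | 24.8 mM |  | one stirred flow tank at steady state, fed with the mixture as stated, mean residence time 5.0 h |
| alder | 31 mM (fed, over 5.00 h) | 93.0 mM | 24.8 mM | 5.0 h | all but starting material at the start; starting material goes in evenly over 5.00 h, the run ends at 5.0 h |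

    starting material ⇌ intermediate (K1 = 0.057, k1 = 0.627 h⁻¹)
    first nucleophile + intermediate → target (k2 = 1050 M⁻¹ h⁻¹)
    second nucleophile + intermediate → other capture product (k3 = 10600 M⁻¹ h⁻¹)
    first nucleophile + target → over-reaction product (k4 = 0.961 M⁻¹ h⁻¹)
    2 starting material → self-condensation product (k5 = 7.07 M⁻¹ h⁻¹)
    intermediate → decomposed reagent (k6 = 0.0951 h⁻¹)

- percentages count the starting material that a species holds: one self-condensation product counts as two
- for a step with 2 of a species take k times the square, and two of it per event
- the stated concentrations are those of everything mixed, before any reaction; amounts are the same in each set-up
- the feed brings no volume worth counting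
- run time (larch): 5.0 h

* the set-up with the highest amount of target at the outlet or at the end, in percent of the starting material put in ("none" if the first two lie within 2 percentage points) (larch / oak / elm / alder / none)
* amount of target at the outlet or at the end, in percent of the starting material put in, larch
* amount of target at the outlet or at the end, in percent of the starting material put in, oak
* amount of target at the outlet or at the end, in percent of the starting material put in, elm
* amount of target at the outlet or at the end, in percent of the starting material put in, alder

Capture by the first nucleophile has a half-life of 0.43 min at the larch charge, against 1.1 h for the forward opening, so the intermediate stays low. Both captures carry the same intermediate concentration, which cancels from their ratio. One concentration remains, 9.21 mM: the even-split level D*, at which the second nucleophile captures as fast as the first nucleophile at its charge. At a level D, the target's branch, target plus over-reaction product, takes D*/(D*+D).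

Larch starts at 24.8 mM, above D*, so the branch gets 27.1%. But not every starting material reaches the fork. Self-condensation against opening stands at x = 0.699 at the charge, and integrating over falling starting material leaves ln(1+x)/x = 75.8% for capture, or 23.5 mM.

Then the level itself moves. Capture spends about 17.1 mM of second nucleophile, so its mean level in larch is nearer 16.2 mM, and the branch rises to 36.2%.

Target is not an end either. Over-reaction is pseudo-first-order at 0.0894 h⁻¹, and target born near 1.59 h keeps 73.8%. Larch is reckoned at 20.3%.

Oak's feed delivers 7.91 mM during that first 1.59 h, below D*. The mean level of second nucleophile in oak over that time is taken as about 3.96 mM, and oak's branch as 70.0%. The objection is that dosing continues afterwards, while first-order opening at that time still runs at 36.8% of its first pace. Capture's spending of second nucleophile, left out of this mean, pulls the other way. Oak is reckoned at 39.1%, twice larch. Alder and elm are left unreckoned here.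

The forecast gives oak, with 19%, 37%, 19% and 20.5% for larch, oak, elm and alder, holding that “feeding it slowly keeps it scarce while most of the starting material is turning over”.

The flask gives oak: larch 18.8% against the reckoned 20.3%, oak 37.3% against 39.1%, elm 19.0%, alder 17.8%. At 2.50 h oak holds 32.1% of its whole second nucleophile charge, or 7.96 mM, while 82.9% of its first nucleophile puts D* at 7.64 mM, so the fork in oak at that moment splits about evenly. The neighbour of alder charged with 37 mM of first nucleophile has D* at 3.67 mM, below alder's, and ends with 10.5% target and 50.5% other capture product.

The rate constants were chosen freely; the flask was simulated.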